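## Analysis of the target

Target 19 is a fully substituted cyclobutane, numbered here C1 (H, CO2Me), C2 (H, CO2H), C3 and C4 (each a quaternary carbon with a methyl group and a 4-methoxy-3-methyl-2-pyron-6-yl ring). All four ring carbons are stereocentres (1R,2S,3R,4S in this numbering): the two carboxyl groups and the two methyl groups share one face, the two pyrones the other. The skeleton would be meso if the two carboxyl groups were alike, so the absolute configuration is only the choice of which of two enantiotopic carboxyl groups is the methyl ester. Sensitive features are the 2-pyrones (vinylogous lactones, opened by hard nucleophiles and reduced on hydrogenation) and the cis ester–acid pair (activation of the acid returns a meso anhydride). H1 and H2 also stand in a 1,5-dicarbonyl relation, through the ring, to the acyl-type groups on C3/C4, so strong base can open the strained ring by retro-Michael cleavage. The difficulty is the C3–C4 bond: two adjacent, cis-substituted quaternary centres, each with a heteroaryl group, which makes an intermolecular union of C3 with C4 or a late alkylation at these carbons unattractive. The strategy rests on the cis relation of the two pyrone C6 atoms on C3 and C4: they can be the two ends of a –CH=CH– bridge, which turns the cyclobutane into a bicyclo[2.2.0]hex-5-ene. That bicycle is the valence isomer of a cyclohexa-1,3-diene with the methyl groups on the diene termini and the C1/C2 carboxyls tied as a cis anhydride, so C3–C4 can be made by an intramolecular photochemical 4π closure.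

## Retrosynthetic reasoning

**19 ⇒ 18.** The last operation only unmasks the C2 acid. The acid has to be covered during the basic and methylating steps, and a second methyl ester would make the molecule meso, so an acid-labile tert-butyl ester is carried in 18.

**18 ⇒ 17 ⇒ 16 ⇒ 15 ⇒ 12 + 13.** Each pyrone is cut at the lactone bond O1–C2 and at C5–C6. This returns pyrone C6 as an aldehyde carbon of dialdehyde 12 and C2–C5 as the chain of keto ester 13, used as its dianion 14. The cut is placed here because C6 then sits at the aldehyde level, which is what alkene cleavage delivers, and because the aldehydes of 12 have quaternary α-carbons and cannot enolise. Forward, both arms are grown at once: double aldol to 15, oxidation to 16, lactonisation to 17 and O-methylation to 18.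

**12 ⇒ 10.** The two cis formyl carbons are joined into one C=C, which gives the bicyclic alkene 10. One functional group then stands for both pyrone attachment points, and their cis relation is guaranteed by the ring. Forward, ozonolysis through ozonide 11 must cleave a strained, unhindered cis alkene.

**10 ⇒ 9 ⇒ 8.** The two different esters are traced back to the meso anhydride 8. Forward, an alkaloid-mediated alcoholysis distinguishes the enantiotopic carbonyls and so introduces the absolute configuration of all four centres in 9. The tert-butyl group is then put on by O-alkylation, without activating the carboxyl group.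

**8 ⇒ 7 (key).** The bridgehead–bridgehead bond of 8, which is the C3–C4 bond of the target, is cut. This gives the flat diene 7, whose two methyl-bearing termini must bond to each other on irradiation. The congested bond is thus made intramolecularly, the methyl groups are cis by ring fusion, and only one facial question remains.

**7 ⇒ 6 ⇒ 4 (via 5).** The diene is an arene with two hydrogens added across the carboxyl-bearing carbons; these become H1 and H2 of the target. Forward, a dissolving-metal 1,2-reduction of the phthalate 5 gives acid 6, and dehydration funnels it to the cis-fused anhydride 7.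

**4 ⇒ 3 ⇒ 1 + 2.** The 3,6-dimethylphthalic framework comes from the Diels–Alder adduct 3 of furan 1 and maleic anhydride 2 by dehydrative aromatisation.

## Alternatives that were turned down

**Alternative 1:** The pyrones are disconnected first, back to a cyclobutane with two cis acetyl groups on C3/C4 and acetoxymethyl groups on C1/C2. Forward, the bis(silyl enol ether) A1 would be acylated twice with methylmalonyl dichloride A2 to close both pyrone rings, giving the meso bis(hydroxypyrone) diacetate A3.
- For: both heterocycles arise in one flask at the final oxidation level. On this point it is stronger than the chosen route, which needs aldol, oxidation and lactonisation. The neopentyl methyl ketones can enolise in one direction only.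
- Against: the disconnection leaves the real problem untouched, since the cyclobutane with vicinal quaternary centres behind A1 still has to be made. The acylation liberates HCl next to two enol ethers that are 1,4-related and can condense with each other. C1 and C2 are carried three oxidation steps below the target, so after A3 two alcohols must be unveiled, desymmetrised in the presence of two acidic hydroxypyrones and oxidised to acid and ester.
- Comparison: the chosen route has a longer pyrone sequence, but it delivers the ring itself, and it carries C1/C2 at the carboxyl level from the first step and uses them for the desymmetrisation.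

**Alternative 2:** The ring is taken from cyclobutane-1,2,3,4-tetracarboxylic dianhydride A4, converted into the imide diacid A5. Forward, excess lithium amide base and a methyl halide would methylate both ring-fusion carbons to give the dimethyl imide diacid A6.
- For: no ring has to be formed. The anti arrangement of the two anhydrides in A4 already matches the trans relation of pyrones and carboxyls. The imide carbons are at the acid level, so a triketide could be reached by acylation without a separate oxidation; on these points it is stronger.
- Against: the key step must turn two tertiary C–H bonds into the vicinal quaternary pair by enolate alkylation. The enolate is an sp2 carbon at the fusion of a four- and a five-membered ring, four C–H acids compete in a polyanion, and the second methyl must enter cis to the first. Afterwards a doubly neopentyl imide must be hydrolysed, two hindered acyl groups that prefer to close on each other must be elaborated in two directions, and the two acids still need desymmetrising.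
- Comparison: the chosen route forms the same bond in one geometrically enforced intramolecular event and reaches the pyrone stage from two free, non-enolisable aldehydes.

**Alternative 3:** The ring is cut into two alkenes. Forward, irradiation of the (S)-butenolide A7 with the tetrasubstituted cyclic alkene A8 would give the tricyclic lactone A9, with C1–C4 and C2–C3 formed together.
- For: it is convergent, and the ring, both quaternary carbons and all four stereocentres arise in one step. The two carboxyl carbons are born different (lactone carbonyl against carbinol carbon), so neither a desymmetrisation nor the tert-butyl protection is needed. The absolute configuration comes from a purchased stereocentre. On all these points it is stronger.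
- Against: a stepwise triplet cycloaddition has to deliver two selectivities at once. One is the butenolide face. The other is the syn/anti orientation of A8, whose alkene carbons carry a methyl and a ring methylene of nearly the same size, so the usual preference for cis-anti-cis adducts has little to work with. The 1,4-biradical from an alkene with many allylic hydrogens can also disproportionate. After A9 the lactone has to be opened and its carbinol carbon degraded to the ester level, which destroys the bought centre, and pivalate and acetonide must be handled.
- Comparison: in the chosen route the relative configuration is largely enforced by ring fusion, leaving one facial question, and the absolute configuration comes from a reagent available in both pseudo-enantiomeric forms.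

Key step: step 5

Assumption: quinidine is taken to open the carbonyl on the ring carbon that becomes C1 of the target, by analogy with cis-fused bicyclic succinic anhydrides. Its pseudo-enantiomer quinine gives the mirror-image half-ester, so the configuration of 9 is to be confirmed by correlation and the alkaloid exchanged if necessary.

## Route

Step 1
Reactants: 1 2,5-dimethylfuran; 2 maleic anhydride
Product: 3 exo-1,4-dimethyl-7-oxabicyclo[2.2.1]hept-5-ene-2,3-dicarboxylic anhydride (meso)
Conditions: Et2O, rt, 24 h
Reagents that add atoms: none
Why: Diels–Alder reaction of an electron-rich furan with a reactive dienophile; the reversible addition settles on the crystalline exo adduct, whose configuration is erased in step 2.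

Step 2
Reactants: 3 exo-1,4-dimethyl-7-oxabicyclo[2.2.1]hept-5-ene-2,3-dicarboxylic anhydride
Product: 4 3,6-dimethylphthalic anhydride
Conditions: 90% H2SO4, −5 to 0 °C; then ice
Reagents that add atoms: none
Why: Acid-mediated opening of the oxygen bridge and loss of water aromatises the ring; the low temperature suppresses the retro-Diels–Alder reaction of 3.

Step 3
Reactants: 4 3,6-dimethylphthalic anhydride
Product: 6 trans-3,6-dimethylcyclohexa-3,5-diene-1,2-dicarboxylic acid (racemic), via disodium 3,6-dimethylphthalate 5 (not isolated)
Conditions: 2 M NaOH, 60 °C; then NaOAc, AcOH (portionwise), 3% Na/Hg, H2O, 0–5 °C; then 20% H2SO4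
Reagents that add atoms: sodium hydroxide, [Na+].[OH-]
Why: Dissolving-metal reduction of a phthalate: two electrons and two protons enter through the bis-enediol, so the hydrogens end on the two carboxyl-bearing carbons and the C3=C4–C5=C6 diene with the methyls on its termini is left. The trans acid is expected, as for phthalic acid itself, and the configuration at C1/C2 is corrected in step 4.

Step 4
Reactants: 6 trans-3,6-dimethylcyclohexa-3,5-diene-1,2-dicarboxylic acid
Product: 7 cis-3,6-dimethylcyclohexa-3,5-diene-1,2-dicarboxylic anhydride (meso)
Conditions: Ac2O, 100 °C, 10–15 min; evaporate, crystallise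
Reagents that add atoms: none
Why: Dehydration through the mixed anhydride; the allylic α-hydrogen epimerises through the enol and only the cis acid closes to an unstrained five-membered anhydride, so the trans acid is funnelled to the cis-fused product as in the unsubstituted series. Short heating limits migration of the diene into conjugation.

Step 5
Reactants: 7 cis-3,6-dimethylcyclohexa-3,5-diene-1,2-dicarboxylic anhydride
Product: 8 exo-1,4-dimethylbicyclo[2.2.0]hex-5-ene-2,3-dicarboxylic anhydride (meso; anhydride anti to the etheno bridge, cis to both bridgehead methyls)
Conditions: hν (254 nm, quartz), Et2O (0.01 M), Ar, 0–5 °C, to partial conversion; recover 7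
Reagents that add atoms: none
Why: Excitation of the cisoid diene (π→π*, about 265 nm) is followed by disrotatory 4π electrocyclisation, the photochemically allowed mode, in which the two methyl-bearing termini C3 and C6 bond to each other. The closest known reaction type is the photochemical valence isomerisation of cis-1,2-dihydrophthalic anhydride to bicyclo[2.2.0]hex-5-ene-2,3-dicarboxylic anhydride. The one new σ bond closes the cyclobutane C1–C2–C3–C6, which is the ring of the target, and with it the cyclobutene C3–C4=C5–C6, both by 4π disrotatory closure. The two new quaternary stereocentres are the bridgeheads: their methyls must be cis because the bicycle can only be cis-fused, and their relation to C1/C2 is set by the folding direction. The ring is expected to fold so that the etheno bridge ends on the face away from the cis-fused anhydride, which would otherwise be pressed into the concave face against C4=C5; this places the carbonyl carbons cis to the methyls. The competing conrotatory 6π opening would put an E double bond into a nine-membered cyclic anhydride and is therefore disfavoured and reversible, so closure should prevail. Dilution, low temperature and partial conversion limit dimerisation and secondary photolysis.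

Step 6
Reactants: 8 exo-1,4-dimethylbicyclo[2.2.0]hex-5-ene-2,3-dicarboxylic anhydride
Product: 9 (1R,2S,3R,4S)-3-(methoxycarbonyl)-1,4-dimethylbicyclo[2.2.0]hex-5-ene-2-carboxylic acid
Conditions: quinidine (1.1 equiv), MeOH (3 equiv), toluene, −55 °C; 2 M HCl work-up
Reagents that add atoms: methanol, CO
Why: Cinchona-alkaloid-mediated desymmetrising methanolysis of a meso cyclic anhydride (general-base delivery of methanol to one enantiotopic carbonyl from the open convex face). No new centre is formed, but the four existing ones become defined in the absolute sense.

Step 7
Reactants: 9 (1R,2S,3R,4S)-3-(methoxycarbonyl)-1,4-dimethylbicyclo[2.2.0]hex-5-ene-2-carboxylic acid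
Product: 10 2-tert-butyl 3-methyl (1R,2S,3R,4S)-1,4-dimethylbicyclo[2.2.0]hex-5-ene-2,3-dicarboxylate
Conditions: t-BuOC(=NH)CCl3 (2.5 equiv), CH2Cl2/cyclohexane, rt
Reagents that add atoms: tert-butyl 2,2,2-trichloroacetimidate, CC(C)(C)OC(=N)C(Cl)(Cl)Cl
Why: Imidate esterification: the acid protonates the imidate and the carboxylate is O-alkylated by the tert-butyl cation. The carboxyl carbon is never activated, so the half-ester cannot return to the meso anhydride and the enantiomeric purity is kept.

Step 8
Reactants: 10 2-tert-butyl 3-methyl (1R,2S,3R,4S)-1,4-dimethylbicyclo[2.2.0]hex-5-ene-2,3-dicarboxylate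
Product: 12 1-tert-butyl 2-methyl (1S,2R,3S,4R)-3,4-diformyl-3,4-dimethylcyclobutane-1,2-dicarboxylate, via secondary ozonide 11 (not isolated)
Conditions: O3, CH2Cl2, −78 °C; then PPh3, −78 °C to rt; non-aqueous work-up
Reagents that add atoms: ozone, [O-][O+]=O
Why: Ozonolysis of a strained cis-disubstituted cyclobutene, with reduction of the ozonide by the phosphine. The aldehydes have quaternary α-carbons and cannot epimerise, and water is excluded so that the cis dialdehyde is not held as a cyclic hydrate.

Step 9
Reactants: 12 1-tert-butyl 2-methyl (1S,2R,3S,4R)-3,4-diformyl-3,4-dimethylcyclobutane-1,2-dicarboxylate; 13 methyl 2-methylacetoacetate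
Product: 15 1-tert-butyl 2-methyl (1S,2R,3S,4R)-3,4-bis(1-hydroxy-5-methoxy-4-methyl-3,5-dioxopentyl)-3,4-dimethylcyclobutane-1,2-dicarboxylate (mixture of diastereomers in the side chains), via dilithio dianion 14 (not isolated)
Conditions: 13 (4.4 equiv), LiN(i-Pr)2 (8.8 equiv), THF, 0 °C; then 12, −78 °C; AcOH, −78 °C
Reagents that add atoms: none
Why: Aldol addition of a β-keto ester dianion, which reacts at its terminal (γ) carbon, far faster with aldehydes than with the ring esters at −78 °C. The new carbinol and α-methyl centres are not controlled and are removed in steps 10 and 11.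

Step 10
Reactants: 15 bis(δ-hydroxy-β-keto ester)
Product: 16 1-tert-butyl 2-methyl (1S,2R,3S,4R)-3,4-bis(5-methoxy-4-methyl-3,5-dioxopentanoyl)-3,4-dimethylcyclobutane-1,2-dicarboxylate
Conditions: Dess–Martin periodinane (3 equiv), CH2Cl2, 0 °C to rt
Reagents that add atoms: none
Why: Hypervalent-iodine oxidation of the two secondary alcohols under neutral conditions gives the β,δ-diketo esters without touching the ring esters or their α-hydrogens.

Step 11
Reactants: 16 bis(β,δ-diketo ester)
Product: 17 1-tert-butyl 2-methyl (1S,2R,3S,4R)-3,4-bis(4-hydroxy-3-methyl-2-oxo-2H-pyran-6-yl)-3,4-dimethylcyclobutane-1,2-dicarboxylate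
Conditions: DBU (4 equiv), toluene, rt; then 1 M HCl
Reagents that add atoms: none
Why: Base-mediated lactonisation of a triketide: the enol oxygen of the δ-ketone attacks the chain ester, methanol leaves and the 4-hydroxy-2-pyrone forms. DBU is too weak to deprotonate the ring esters, so the retro-Michael ring opening is not triggered.

Step 12
Reactants: 17 bis(4-hydroxy-2-pyrone)
Product: 18 1-tert-butyl 2-methyl (1S,2R,3S,4R)-3,4-bis(4-methoxy-3-methyl-2-oxo-2H-pyran-6-yl)-3,4-dimethylcyclobutane-1,2-dicarboxylate
Conditions: Me2SO4 (3 equiv), K2CO3 (4 equiv), acetone, rt to 40 °C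
Reagents that add atoms: dimethyl sulfate, COS(=O)(=O)OC
Why: O-Alkylation of the pyronate; with carbonate and dimethyl sulfate in acetone, methylation at the 4-oxygen, which keeps the 2-pyrone, is the expected course.

Step 13
Reactants: 18 bis(4-methoxy-2-pyrone) tert-butyl methyl diester
Product: 19 (1S,2R,3S,4R)-2-(methoxycarbonyl)-3,4-bis(4-methoxy-3-methyl-2-oxo-2H-pyran-6-yl)-3,4-dimethylcyclobutane-1-carboxylic acid (target)
Conditions: CF3CO2H/CH2Cl2 (1:3), 0 °C to rt
Reagents that add atoms: none
Why: Acidolysis of the tert-butyl ester by alkyl–oxygen cleavage; the methyl ester, the methoxypyrones and all stereocentres are inert to the acid.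

## Compound list

1 | 2,5-dimethylfuran | Cc1ccc(C)o1 | starting material
2 | maleic anhydride | O=C1C=CC(=O)O1 | starting material
3 | exo-1,4-dimethyl-7-oxabicyclo[2.2.1]hept-5-ene-2,3-dicarboxylic anhydride (meso) | C[C@]12C=C[C@](C)(O1)[C@@H]3C(=O)OC(=O)[C@H]23 | intermediate
4 | 3,6-dimethylphthalic anhydride | Cc1ccc(C)c2C(=O)OC(=O)c12 | intermediate
5 | disodium 3,6-dimethylphthalate | Cc1ccc(C)c(C(=O)[O-])c1C(=O)[O-].[Na+].[Na+] | intermediate (not isolated)
6 | trans-3,6-dimethylcyclohexa-3,5-diene-1,2-dicarboxylic acid (racemic; one enantiomer drawn) | OC(=O)[C@@H]1[C@@H](C(=O)O)C(C)=CC=C1C | intermediate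
7 | cis-3,6-dimethylcyclohexa-3,5-diene-1,2-dicarboxylic anhydride (meso) | O=C1OC(=O)[C@@H]2[C@H]1C(C)=CC=C2C | intermediate
8 | exo-1,4-dimethylbicyclo[2.2.0]hex-5-ene-2,3-dicarboxylic anhydride (meso) | O=C1OC(=O)[C@@H]2[C@H]1[C@]3(C)[C@@]2(C)C=C3 | intermediate
9 | (1R,2S,3R,4S)-3-(methoxycarbonyl)-1,4-dimethylbicyclo[2.2.0]hex-5-ene-2-carboxylic acid | COC(=O)[C@@H]1[C@H](C(=O)O)[C@]2(C)[C@@]1(C)C=C2 | intermediate
10 | 2-tert-butyl 3-methyl (1R,2S,3R,4S)-1,4-dimethylbicyclo[2.2.0]hex-5-ene-2,3-dicarboxylate | COC(=O)[C@@H]1[C@H](C(=O)OC(C)(C)C)[C@]2(C)[C@@]1(C)C=C2 | intermediate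
11 | secondary ozonide of 10 (1,2,4-trioxolane bridging the two former alkene carbons; either orientation of the bridge, acetal carbons not defined) | COC(=O)[C@@H]1[C@H](C(=O)OC(C)(C)C)[C@]2(C)[C@@]1(C)C3OOC2O3 | intermediate (not isolated)
12 | 1-tert-butyl 2-methyl (1S,2R,3S,4R)-3,4-diformyl-3,4-dimethylcyclobutane-1,2-dicarboxylate | COC(=O)[C@@H]1[C@H](C(=O)OC(C)(C)C)[C@@](C)(C=O)[C@@]1(C)C=O | intermediate
13 | methyl 2-methylacetoacetate (methyl 2-methyl-3-oxobutanoate) | COC(=O)C(C)C(C)=O | starting material
14 | dilithio dianion of 13 | [Li+].[Li+].C=C([O-])C(C)=C([O-])OC | intermediate (not isolated)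
15 | 1-tert-butyl 2-methyl (1S,2R,3S,4R)-3,4-bis(1-hydroxy-5-methoxy-4-methyl-3,5-dioxopentyl)-3,4-dimethylcyclobutane-1,2-dicarboxylate (side-chain centres as a mixture) | COC(=O)[C@@H]1[C@H](C(=O)OC(C)(C)C)[C@@](C)(C(O)CC(=O)C(C)C(=O)OC)[C@@]1(C)C(O)CC(=O)C(C)C(=O)OC | intermediate
16 | 1-tert-butyl 2-methyl (1S,2R,3S,4R)-3,4-bis(5-methoxy-4-methyl-3,5-dioxopentanoyl)-3,4-dimethylcyclobutane-1,2-dicarboxylate (α-methyl centres as a mixture) | COC(=O)[C@@H]1[C@H](C(=O)OC(C)(C)C)[C@@](C)(C(=O)CC(=O)C(C)C(=O)OC)[C@@]1(C)C(=O)CC(=O)C(C)C(=O)OC | intermediate
17 | 1-tert-butyl 2-methyl (1S,2R,3S,4R)-3,4-bis(4-hydroxy-3-methyl-2-oxo-2H-pyran-6-yl)-3,4-dimethylcyclobutane-1,2-dicarboxylate | COC(=O)[C@@H]1[C@H](C(=O)OC(C)(C)C)[C@@](C)(c2cc(O)c(C)c(=O)o2)[C@@]1(C)c1cc(O)c(C)c(=O)o1 | intermediate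
18 | 1-tert-butyl 2-methyl (1S,2R,3S,4R)-3,4-bis(4-methoxy-3-methyl-2-oxo-2H-pyran-6-yl)-3,4-dimethylcyclobutane-1,2-dicarboxylate | COC(=O)[C@@H]1[C@H](C(=O)OC(C)(C)C)[C@@](C)(c2cc(OC)c(C)c(=O)o2)[C@@]1(C)c1cc(OC)c(C)c(=O)o1 | intermediate
19 | (1S,2R,3S,4R)-2-(methoxycarbonyl)-3,4-bis(4-methoxy-3-methyl-2-oxo-2H-pyran-6-yl)-3,4-dimethylcyclobutane-1-carboxylic acid | COC(=O)[C@@H]1[C@H](C(=O)O)[C@@](C)(c2cc(OC)c(C)c(=O)o2)[C@@]1(C)c1cc(OC)c(C)c(=O)o1 | target

## Step count and least certain steps

Total step count: 13. Longest linear sequence: 13 steps (1 and 2 to 19; 13 enters at step 9).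

**Step 5 (key step).** The most likely failure is folding of the excited diene toward the anhydride face, that is, poor facial selectivity of the disrotatory closure. The discrimination rests only on the steric demand of the five-membered ring against two methyl groups that it must eclipse, and the wrong sense would carry the cyclobutene syn to the carbonyls into the C3/C4-epimeric series. A second concern is inefficient closure, with dimerisation or hydrogen shifts taking over as the product accumulates.
The fallback makes the ring by an intermolecular sensitised [2+2] photocycloaddition; it sets out from maleic anhydride 2 and comes back at dialdehyde 12. 2,3-Dimethylmaleic anhydride would be reduced with LiAlH4 to (Z)-2,3-dimethylbut-2-ene-1,4-diol F1 and ketalised with 2,2-dimethoxypropane to 2,2,5,6-tetramethyl-4,7-dihydro-1,3-dioxepine F2. Irradiation of 2 with F2 in the presence of acetophenone should give the meso cis-anti-cis cyclobutane anhydride F3. The methods of steps 6 and 7 would then give the half-ester F4 and the tert-butyl methyl diester F5. Aqueous acetic acid would free the diol F6, and Swern oxidation of F6 gives 12. Its weak point is the syn/anti orientation of F2, so it is held in reserve.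

**Step 3.** Electron uptake may be slow because both carboxyl groups are twisted out of the ring plane by the flanking methyl groups. Once formed, the 3,5-diene can migrate into conjugation with the carboxyls if the medium becomes basic or warm.
The fallback avoids the arene altogether; it sets out from adduct 3 and comes back at anhydride 7. The oxygen bridge of 3 would be removed reductively with low-valent titanium (TiCl4/Zn, THF, 0 °C): both allylic C–O bonds are cleaved and the 1,3-diene is formed directly. The cis relation at the anhydride carbons is already present in 3, so no new compound intervenes.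

**Step 6.** Insufficient enantiotopic discrimination is possible, because both carbonyls are shielded on one side by the cis bridgehead methyls and the substrate differs from the usual bicyclic anhydrides; the sense of induction also rests on analogy.
The fallback is a resolution; it sets out from 8 and comes back at 9. Methanolysis of 8 with MeOH/Et3N would give the racemic half-ester F7. Crystallisation with 1-phenylethylamine (whichever enantiomer gives the less soluble salt of the wanted acid) would give the diastereomerically pure ammonium salt F8, and acidification of F8 returns 9.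

**Step 9.** Two processes may interfere. After the first addition the alkoxide can add to the neighbouring cis aldehyde, and this lactolate formation stalls the second addition. Excess dianion can also abstract H1/H2 next to the ring esters, which opens the ring by retro-Michael cleavage.
The fallback uses no basic intermediate; it sets out from 12 and 13 and comes back at 15. Keto ester 13 would be silylated twice (Me3SiCl/Et3N, then LiN(i-Pr)2/Me3SiCl) to 1-methoxy-2-methyl-1,3-bis(trimethylsilyloxy)buta-1,3-diene F9. A vinylogous Mukaiyama aldol of F9 with 12 (BF3·OEt2, CH2Cl2, −78 °C) gives 15 after desilylating work-up.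

**Step 11.** Compound 16 holds a cis 1,4-diketone across C3–C4, so the doubly activated methylene of one arm can add to the ketone of the other. This cross-arm aldol condensation to a five-membered carbocycle competes with lactonisation.
The fallback never passes through the diketone; it sets out from 15 and comes back at 18, replacing steps 10 to 12. Lactonisation of 15 (K2CO3, MeOH) would give the bis(4-hydroxy-3-methyl-5,6-dihydro-2-pyranone) F10. Methylation (Me2SO4, K2CO3, acetone) would give the bis(4-methoxy-3-methyl-5,6-dihydro-2-pyranone) F11, and dehydrogenation of F11 with DDQ in hot dioxane gives 18. This order also removes the 2-pyrone/4-pyrone ambiguity of step 12.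

## Further compounds

F1 | step 5 | (Z)-2,3-dimethylbut-2-ene-1,4-diol | OC/C(C)=C(C)\CO
F2 | step 5 | 2,2,5,6-tetramethyl-4,7-dihydro-1,3-dioxepine | CC1=C(C)COC(C)(C)OC1
F3 | step 5 | meso cis-anti-cis [2+2] adduct of 2 and F2 (cyclobutane anhydride with the dioxepane ring trans to the anhydride, methyls cis to it) | O=C1OC(=O)[C@@H]2[C@H]1[C@@](C)(C3)[C@@]2(C)COC(C)(C)O3
F4 | step 5 | methyl half-ester from quinidine-mediated methanolysis of F3 | COC(=O)[C@@H]1[C@H](C(=O)O)[C@@](C)(C2)[C@@]1(C)COC(C)(C)O2
F5 | step 5 | tert-butyl methyl diester of F4 (acetonide) | COC(=O)[C@@H]1[C@H](C(=O)OC(C)(C)C)[C@@](C)(C2)[C@@]1(C)COC(C)(C)O2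
F6 | step 5 | 1-tert-butyl 2-methyl (1S,2R,3S,4R)-3,4-bis(hydroxymethyl)-3,4-dimethylcyclobutane-1,2-dicarboxylate | COC(=O)[C@@H]1[C@H](C(=O)OC(C)(C)C)[C@@](C)(CO)[C@@]1(C)CO
F0 | step 3 | none | none
F7 | step 6 | racemic 3-(methoxycarbonyl)-1,4-dimethylbicyclo[2.2.0]hex-5-ene-2-carboxylic acid (racemate; one enantiomer drawn) | COC(=O)[C@@H]1[C@H](C(=O)O)[C@]2(C)[C@@]1(C)C=C2
F8 | step 6 | 1-phenylethylammonium salt of 9 (amine stereochemistry not shown) | COC(=O)[C@@H]1[C@H](C(=O)[O-])[C@]2(C)[C@@]1(C)C=C2.CC([NH3+])c1ccccc1
F9 | step 9 | 1-methoxy-2-methyl-1,3-bis(trimethylsilyloxy)buta-1,3-diene | COC(O[Si](C)(C)C)=C(C)C(=C)O[Si](C)(C)C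
F10 | step 11 | 1-tert-butyl 2-methyl 3,4-bis(4-hydroxy-3-methyl-2-oxo-5,6-dihydro-2H-pyran-6-yl)-3,4-dimethylcyclobutane-1,2-dicarboxylate (ring centres as in 15, lactone C6 centres as a mixture) | COC(=O)[C@@H]1[C@H](C(=O)OC(C)(C)C)[C@@](C)(C2CC(O)=C(C)C(=O)O2)[C@@]1(C)C1CC(O)=C(C)C(=O)O1
F11 | step 11 | 1-tert-butyl 2-methyl 3,4-bis(4-methoxy-3-methyl-2-oxo-5,6-dihydro-2H-pyran-6-yl)-3,4-dimethylcyclobutane-1,2-dicarboxylate (lactone C6 centres as a mixture) | COC(=O)[C@@H]1[C@H](C(=O)OC(C)(C)C)[C@@](C)(C2CC(OC)=C(C)C(=O)O2)[C@@]1(C)C1CC(OC)=C(C)C(=O)O1
A1 | alternative 1 | bis(trimethylsilyl enol ether) of the meso cis-3,4-diacetyl-3,4-dimethylcyclobutane-1,2-diyldimethyl diacetate | CC(=O)OC[C@@H]1[C@H](COC(C)=O)[C@@](C)(C(=C)O[Si](C)(C)C)[C@@]1(C)C(=C)O[Si](C)(C)C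
A2 | alternative 1 | methylmalonyl dichloride | CC(C(=O)Cl)C(=O)Cl
A3 | alternative 1 | meso bis(4-hydroxy-3-methyl-2-pyron-6-yl) diacetate | CC(=O)OC[C@@H]1[C@H](COC(C)=O)[C@@](C)(c2cc(O)c(C)c(=O)o2)[C@@]1(C)c1cc(O)c(C)c(=O)o1
A4 | alternative 2 | cis,trans,cis-cyclobutane-1,2,3,4-tetracarboxylic dianhydride | O=C1OC(=O)[C@@H]2[C@H]1[C@@H](C(=O)O3)[C@H]2C3=O
A5 | alternative 2 | N-(4-methoxybenzyl) imide diacid from A4 (meso) | OC(=O)[C@@H]1[C@H](C(=O)O)[C@@H](C2=O)[C@H]1C(=O)N2Cc1ccc(OC)cc1
A6 | alternative 2 | 3,4-dimethyl imide diacid (meso) | OC(=O)[C@@H]1[C@H](C(=O)O)[C@@](C)(C2=O)[C@@]1(C)C(=O)N2Cc1ccc(OC)cc1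
A7 | alternative 3 | (S)-5-(pivaloyloxymethyl)furan-2(5H)-one | O1[C@H](COC(=O)C(C)(C)C)C=CC1=O
A8 | alternative 3 | 2,2,5,6-tetramethyl-4,7-dihydro-1,3-dioxepine | CC1=C(C)COC(C)(C)OC1
A9 | alternative 3 | cis-anti-cis tricyclic lactone photoadduct | O1[C@H](COC(=O)C(C)(C)C)[C@@H]2[C@H](C1=O)[C@@](C)(C3)[C@@]2(C)COC(C)(C)O3
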